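## The problem

Arzanol (18) consists of two fully substituted six-membered rings joined only through a methylene carbon: ring A is a 4-hydroxypyran-2-one (O1, lactone carbonyl C2, C3 carrying the bridge, C4 hydroxyl, C5 methyl, C6 ethyl) and ring B is an acylphloroglucinol (C1' carrying the bridge, hydroxyls at C2', C4' and C6', prenyl at C3', acetyl at C5'). The molecule has no stereocentre, so nothing has to be set or relayed; the only geometric question is the configuration of an enol double bond in an intermediate. The real difficulties are the substitution pattern and the sensitivity: six substituents must be placed on ring B without isomers. The prenyl double bond does not survive hydrogenation and cyclises onto a flanking phenol under protic or Lewis acid. The free triphenol is easily oxidised, and the CH2 link between two enolic rings can be cleaved under forcing acid or base. The feature that makes the key step possible is that O1–C2 of ring A is the ester bond of an enol and that C3 lies between this ester carbonyl and C4. Once O1–C2 exists as an enol ester of a 3-arylpropanoic acid, C3 is an ester α-carbon facing a neighbouring ester carbon (C4), so the last ring bond C3–C4 is a Claisen bond. The bridge CH2 and ring B are then the β-carbon and aryl group of a hydrocinnamic acid, and O1, C6, C5 and C4 come from a commercial β-keto ester.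

## Retrosynthesis

**C3'–prenyl bond (18 to 16 and 17).** The prenyl group is removed first, because it tolerates neither the hydrogenolysis nor the Lewis acid used earlier. The precursor 16 has a single free aromatic position, so the forward alkylation with 17 only has to choose carbon over oxygen, not between ring positions.

**C5'–acetyl bond (16 to 14 and 15).** The acetyl group is cut next. In triphenol 14 the two open positions C3' and C5' are equivalent by symmetry, so a single electrophilic acylation with 15 needs no regiocontrol. Carrying the ketone through the enolate chemistry of the key step would add acidic protons and an electrophile to that step, which argues against introducing it earlier.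

**Three O–benzyl bonds (14 to 13).** The phenols are masked as benzyl ethers. These tolerate the strong amide base of the ring closure, and they come off in one neutral hydrogenolysis before any alkene is present.

**C3–C4 of ring A (13 to 11, via 12).** This is the central cut. Opening ring A here, rather than at the more usual lactone bond O1–C2, turns the pyranone into an acyclic enol ester 11 whose two halves are a simple acid and a simple keto ester. It also places the bridge on C3 without any separate alkylation of a preformed pyranone. The forward reaction must close a six-membered ring by ester-enolate acylation faster than the enolate can fragment. It also requires the (Z) enol geometry, with the acyloxy and methoxycarbonyl groups cis.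

**Enol ester bond O1–C2 (11 to 8 and 9, via 10).** The enol ester is cut into acid chloride 8 and the commercial keto ester 9. The forward acylation must occur at oxygen and through the chelated enolate 10, so that the cis geometry is built in.

**Side chain of the acid (8 to 7, then to 3 and 4, via 5 and 6).** The propanoic acid is traced to aldehyde 3 and Meldrum's acid 4 through a condensation–hydride reduction–decarboxylation sequence. This is preferred over an olefination followed by hydrogenation, which would endanger the benzyl ethers.

**Formyl carbon of the aldehyde (3 to 1, via 2).** The C1'–CHO bond is cut, which leads back to the symmetrical tribenzyl ether of phloroglucinol 1. Its three open ring positions are equivalent, so the forward formylation needs no regiocontrol, and the iminium salt 2 formed first deactivates the ring against a second attack. Introducing the formyl group onto the preformed triether is preferred over benzylating 2,4,6-trihydroxybenzaldehyde, where C-benzylation and the sluggish alkylation of the hydrogen-bonded ortho hydroxyls would have to be managed.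

## Roads not taken

Alternative 1: Ring B would be cut at two bonds on adjacent carbons, C4'–O and C5'–C(acetyl), so that the hydroxyl and the acetyl group arrive together from acetic acid (A2).
- Forward step: fluoride (CsF) removes the silyl group of the ortho-silyl aryl triflate A1 and leaves a strained triple bond between C4' and C5'. The carboxylate of A2 adds through oxygen at C4', the carbon remote from the C6' methoxy group. The aryl anion at C5' then takes the acetyl group by an O-to-C shift to give A3.
- Merits: the reaction is mild and neutral. The regiochemistry is dictated by the inductive effect of the flanking methoxy group. No Lewis acid comes near the methylene bridge and over-acylation is impossible. In these respects it is better than step 7 of the chosen plan.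
- Weak points: A1 is a penta-substituted arene that already carries ring A, the bridge and a silyl/triflate pair, and would itself need a long synthesis. The pyranone must travel as its 4-methyl ether. After A3 there remain a C-prenylation of a monophenol, which is less activated than 16, and three O-demethylations. With the prenyl group present, boron trihalides would cyclise it to a chroman; with demethylation first, the route merely arrives at 16 by a longer path.
- Comparison: the chosen plan has no comparable regiochemical safeguard for the acylation. It does not need one, because the two open positions of 14 are equivalent, and it reaches the same stage in far fewer operations from commercial materials.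

Alternative 2: Ring B would be cut at C3'–C4' and C1'–C2' and assembled from the cyclobutenone A4 and the siloxyalkyne A5.
- Forward step: heating opens A4 to a vinylketene, which adds to A5 in a (2+2) manner. A second ring opening and a six-electron electrocyclisation then give phenol A6.
- Merits: the prenyl group is placed at C3' by construction, and the three oxygens emerge differentiated. This is better than step 8 of the chosen plan, which depends on carbon-versus-oxygen selectivity in a polyphenol.
- Weak points: A4 is the silyl enol ether of a 2-substituted cyclobutane-1,3-dione that already bears the complete ring A, so the pyranone problem is only moved into a fragile component. The thermal cascade runs with a nucleophilic alkene close to a ketene. A6 still lacks the acetyl group, which would have to be introduced by electrophilic or anionic acylation in the presence of the prenyl group and three silicon-based protecting groups.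
- Comparison: the alternative exchanges the late prenylation risk for a late acetylation risk, at a much higher step count. The chosen plan does the acid chemistry before any alkene exists and spends its remaining uncertainty on one final alkylation.

Alternative 3: Ring B would be cut at C5'–C6' and formed by a polyketide-type fold of the triketo ester A7.
- Forward step: Mg(OMe)2 in methanol makes the C6 methylene of A7 attack the C1 ester to give A8, which is the same compound as 16 of the chosen route.
- Merits: no protecting groups and no electrophilic acylation are needed. The fold delivers 16 directly, from which the same last step follows. If A7 were in hand, this would be shorter and cleaner than steps 6 and 7.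
- Weak points: A7 is a 2-substituted 3,5,7-trioxo ester carrying an acidic pyranone. It can lactonise through the C5 enol, dehydrate to a 4-pyranone, or lose the pyranonylmethyl group by retro-Michael cleavage under the basic conditions. Its preparation by polyanion chemistry requires a 3-functionalised pyranone, so ring A and the bridge must be solved separately.
- Comparison: the alternative is better in protecting-group economy. The chosen plan sets against it that every intermediate is a stable, isolable compound, and that ring A and the bridge are made in the same step from two simple building blocks.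

Key step: step 5

Assumption: arzanol is treated as the 4-hydroxypyran-2-one tautomer without stereocentres; keto ester 9 is used as the commercial racemate, and its stereocentre disappears on enolisation.

Assumption: 1,3,5-tris(benzyloxy)benzene 1 (phloroglucinol tribenzyl ether) is taken as a catalogue compound.

## Steps

Step 1
Reactants: 1 1,3,5-tris(benzyloxy)benzene
Product: 3 2,4,6-tris(benzyloxy)benzaldehyde, via aryl iminium chloride 2 (not isolated)
Conditions: POCl3 (1.5 equiv), DMF, 0 °C → rt; then ice-water, aq NaOAc
Reagents that add atoms: N,N-dimethylformamide, CN(C)C=O; water, O
Why: Vilsmeier–Haack formylation; the chloroiminium ion from DMF and POCl3 attacks one of the three equivalent positions of the electron-rich triether, and the iminium salt 2 so formed deactivates the ring against a second formylation. Buffered aqueous work-up hydrolyses 2 to the aldehyde 3, and the benzyl ethers should survive because no strong Lewis acid is present.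

Step 2
Reactants: 3 2,4,6-tris(benzyloxy)benzaldehyde; 4 Meldrum's acid (2,2-dimethyl-1,3-dioxane-4,6-dione)
Product: 7 3-[2,4,6-tris(benzyloxy)phenyl]propanoic acid, via arylidene Meldrum's acid 5 (not isolated), via arylmethyl Meldrum's acid 6 (not isolated)
Conditions: HCO2H–Et3N (5:2), 95–100 °C; aq HCl work-up
Reagents that add atoms: none
Why: Knoevenagel condensation, conjugate hydride transfer from formate to the arylidene 5, then ring cleavage of 6 with loss of acetone and CO2 in the hot formate medium (one-pot reductive alkylation–decarboxylation of Meldrum's acid); no H2 or Pd is used, so the benzyl ethers should remain.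

Step 3
Reactants: 7 3-[2,4,6-tris(benzyloxy)phenyl]propanoic acid
Product: 8 3-[2,4,6-tris(benzyloxy)phenyl]propanoyl chloride
Conditions: (COCl)2, DMF (cat.), CH2Cl2, 0 °C → rt; used crude
Reagents that add atoms: oxalyl chloride, ClC(=O)C(=O)Cl
Why: Acid chloride formation through the Vilsmeier-type chloroiminium catalyst; no Lewis acid is present, and both ring positions ortho to the side chain are blocked, so cyclisation to an indanone is excluded.

Step 4
Reactants: 9 methyl 2-methyl-3-oxopentanoate (racemic); 8 3-[2,4,6-tris(benzyloxy)phenyl]propanoyl chloride
Product: 11 methyl (Z)-2-methyl-3-{[3-(2,4,6-tris(benzyloxy)phenyl)propanoyl]oxy}pent-2-enoate, via sodium enolate 10 (not isolated)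
Conditions: 9 (1.2 equiv), NaH (1.1 equiv), Et2O, 0 °C; then 8 in toluene, −30 → 0 °C
Reagents that add atoms: none
Why: O-acylation of a β-keto ester enolate; in a weakly coordinating solvent the sodium enolate 10 is a U-shaped chelate with both oxygens on sodium, so acylation at the ketone oxygen should fix acyloxy and ester cis, as in the (Z)-selective phosphorylation and sulfonylation of chelated enolates of 2-substituted 3-oxo esters. C-acylation would have to build a quaternary carbon flanked by three carbonyl groups and is disfavoured with the hard acyl chloride.

Step 5
Reactants: 11 methyl (Z)-2-methyl-3-{[3-(2,4,6-tris(benzyloxy)phenyl)propanoyl]oxy}pent-2-enoate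
Product: 13 6-ethyl-4-hydroxy-5-methyl-3-{[2,4,6-tris(benzyloxy)phenyl]methyl}pyran-2-one, via lithium pyranolate 12 (not isolated)
Conditions: LiN(SiMe3)2 (2.3 equiv), THF, −78 → −20 °C; then 1 M aq HCl
Reagents that add atoms: none
Why: Intramolecular Claisen (Dieckmann) condensation: LiN(SiMe3)2 removes a proton from the only saturated ester α-CH2 of 11, that of the arylpropanoyl group, and the lithium ester enolate adds to the methyl ester carbonyl held cis to it across the enol double bond; the tetrahedral intermediate expels methoxide and the pyran-2,4-dione so formed is deprotonated at once to the 4-oxidopyranone 12, which acid converts into 13. The closest known reactions are the base-mediated closures of O-acyl salicylates to 3-substituted 4-hydroxycoumarins, of β-acyloxy esters to 4-hydroxy-5,6-dihydropyran-2-ones and of N-acyl enamino esters to 4-hydroxypyridin-2-ones. Ring A closes in the 6-(enolendo)-exo-trig mode by forming C3–C4, O1–C2 being already in place, and the bridge CH2 ends up on C3 because it is the β-carbon of the acyl group. No stereocentre is formed. The step needs ring closure to outrun E1cB loss of the keto ester enolate from the lithium enolate (ketene formation) and cleavage of the enol ester by the methoxide set free; the (Z) geometry fixed in step 4 places the ester carbon within reach of a six-membered transition state, so that closure should proceed below the temperature at which such enolates fragment, and a ketene–enolate pair that does form can recombine at oxygen. Deprotonation at the ethyl CH2 (γ to the unsaturated ester) would give a dienolate that has no ring-forming path of its own and can return by proton transfer, whereas only cyclisation ends in the stabilised anion 12, which makes the overall process irreversible. The benzyl ethers and the bridge CH2 are not affected by the amide base.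

Step 6
Reactants: 13 6-ethyl-4-hydroxy-5-methyl-3-{[2,4,6-tris(benzyloxy)phenyl]methyl}pyran-2-one
Product: 14 6-ethyl-4-hydroxy-5-methyl-3-[(2,4,6-trihydroxyphenyl)methyl]pyran-2-one
Conditions: H2 (1 atm), 10% Pd/C, EtOAc–MeOH, rt
Reagents that add atoms: none
Why: Hydrogenolysis of the three benzyl ethers; the tetrasubstituted, conjugated ring A double bonds and the aryl–CH2 carbon–carbon bond should not be reduced under these mild conditions.

Step 7
Reactants: 14 6-ethyl-4-hydroxy-5-methyl-3-[(2,4,6-trihydroxyphenyl)methyl]pyran-2-one; 15 acetic anhydride
Product: 16 3-[(3-acetyl-2,4,6-trihydroxyphenyl)methyl]-6-ethyl-4-hydroxy-5-methylpyran-2-one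
Conditions: 15 (1.1 equiv), BF3·OEt2, dioxane, 0 °C → rt; then aq NaOAc, MeOH
Reagents that add atoms: none
Why: Friedel–Crafts C-acylation of a phloroglucinol; C3' and C5' of 14 are equivalent, so only one mono-ketone can form, and it is held as a deactivating difluoroboron chelate that should suppress a second acylation. The buffered methanolic work-up frees the chelate and cleaves any O-acetate, including one on the acidic C4 hydroxyl of ring A.

Step 8
Reactants: 16 3-[(3-acetyl-2,4,6-trihydroxyphenyl)methyl]-6-ethyl-4-hydroxy-5-methylpyran-2-one; 17 1-bromo-3-methylbut-2-ene (prenyl bromide)
Product: 18 arzanol, 3-{[3-acetyl-2,4,6-trihydroxy-5-(3-methylbut-2-en-1-yl)phenyl]methyl}-6-ethyl-4-hydroxy-5-methylpyran-2-one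
Conditions: 17 (1.1 equiv), DBU (2.5 equiv), THF, 0 °C → rt; aq citric acid work-up
Reagents that add atoms: none
Why: C-alkylation of an ambident acylphloroglucinol anion, as in the direct C-prenylation of phloroacetophenones; the first equivalent of base is taken up by the acidic ring A hydroxyl, whose carbon C3 is blocked, and the less stabilised ring B phenoxide then reacts at C3', its only unsubstituted carbon, the amidinium counter-ion shielding the oxygens.

## Compound list

1 | 1,3,5-tris(benzyloxy)benzene | c1ccc(COc2cc(OCc3ccccc3)cc(OCc3ccccc3)c2)cc1 | starting material
2 | N,N-dimethyl-1-[2,4,6-tris(benzyloxy)phenyl]methaniminium chloride (aryl iminium salt of the Vilsmeier–Haack reaction) | C[N+](C)=Cc1c(OCc2ccccc2)cc(OCc2ccccc2)cc1OCc1ccccc1.[Cl-] | intermediate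
3 | 2,4,6-tris(benzyloxy)benzaldehyde | O=Cc1c(OCc2ccccc2)cc(OCc2ccccc2)cc1OCc1ccccc1 | intermediate
4 | Meldrum's acid (2,2-dimethyl-1,3-dioxane-4,6-dione) | CC1(C)OC(=O)CC(=O)O1 | starting material
5 | 2,2-dimethyl-5-{[2,4,6-tris(benzyloxy)phenyl]methylidene}-1,3-dioxane-4,6-dione | CC1(C)OC(=O)C(=Cc2c(OCc3ccccc3)cc(OCc3ccccc3)cc2OCc2ccccc2)C(=O)O1 | intermediate
6 | 2,2-dimethyl-5-{[2,4,6-tris(benzyloxy)phenyl]methyl}-1,3-dioxane-4,6-dione | CC1(C)OC(=O)C(Cc2c(OCc3ccccc3)cc(OCc3ccccc3)cc2OCc2ccccc2)C(=O)O1 | intermediate
7 | 3-[2,4,6-tris(benzyloxy)phenyl]propanoic acid | OC(=O)CCc1c(OCc2ccccc2)cc(OCc2ccccc2)cc1OCc1ccccc1 | intermediate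
8 | 3-[2,4,6-tris(benzyloxy)phenyl]propanoyl chloride | ClC(=O)CCc1c(OCc2ccccc2)cc(OCc2ccccc2)cc1OCc1ccccc1 | intermediate
9 | methyl 2-methyl-3-oxopentanoate (racemic) | CCC(=O)C(C)C(=O)OC | starting material
10 | sodium (Z)-1-methoxy-2-methyl-1-oxopent-2-en-3-olate (chelated sodium enolate of 9) | CC/C([O-])=C(\C)C(=O)OC.[Na+] | intermediate
11 | methyl (Z)-2-methyl-3-{[3-(2,4,6-tris(benzyloxy)phenyl)propanoyl]oxy}pent-2-enoate | CC/C(OC(=O)CCc1c(OCc2ccccc2)cc(OCc2ccccc2)cc1OCc1ccccc1)=C(\C)C(=O)OC | intermediate
12 | lithium 6-ethyl-5-methyl-2-oxo-3-{[2,4,6-tris(benzyloxy)phenyl]methyl}pyran-4-olate | CCc1oc(=O)c(Cc2c(OCc3ccccc3)cc(OCc3ccccc3)cc2OCc2ccccc2)c([O-])c1C.[Li+] | intermediate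
13 | 6-ethyl-4-hydroxy-5-methyl-3-{[2,4,6-tris(benzyloxy)phenyl]methyl}pyran-2-one | CCc1oc(=O)c(Cc2c(OCc3ccccc3)cc(OCc3ccccc3)cc2OCc2ccccc2)c(O)c1C | intermediate
14 | 6-ethyl-4-hydroxy-5-methyl-3-[(2,4,6-trihydroxyphenyl)methyl]pyran-2-one | CCc1oc(=O)c(Cc2c(O)cc(O)cc2O)c(O)c1C | intermediate
15 | acetic anhydride | CC(=O)OC(C)=O | starting material
16 | 3-[(3-acetyl-2,4,6-trihydroxyphenyl)methyl]-6-ethyl-4-hydroxy-5-methylpyran-2-one | CCc1oc(=O)c(Cc2c(O)cc(O)c(C(C)=O)c2O)c(O)c1C | intermediate
17 | 1-bromo-3-methylbut-2-ene (prenyl bromide) | CC(C)=CCBr | starting material
18 | arzanol, 3-{[3-acetyl-2,4,6-trihydroxy-5-(3-methylbut-2-en-1-yl)phenyl]methyl}-6-ethyl-4-hydroxy-5-methylpyran-2-one | CCc1oc(=O)c(Cc2c(O)c(CC=C(C)C)c(O)c(C(C)=O)c2O)c(O)c1C | target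

## Step count and least certain steps

Total step count: 8. Longest linear sequence: 8 steps (1 to 18); compounds 4, 9, 15 and 17 enter as commercial materials.

**Step 5 (key step).** The lithium enolate may fragment by E1cB expulsion of the keto ester enolate before it cyclises. The methoxide set free may cleave unreacted enol ester, and any (E) isomer carried through cannot close at all. Material would then be lost to acyclic arylpropanoate products instead of ring A. The fallback changes the ring-forming bond; it sets out from aldehyde 3 and returns at 13. Commercial methyl 3-oxopentanoate would be converted into its dianion (NaH, then n-BuLi, THF, 0 °C) and acylated at C4 with N-methoxy-N-methylpropanamide to give methyl 4-methyl-3,5-dioxoheptanoate F1. Heating F1 with DBU in toluene should close the lactone bond O1–C2 with loss of methanol and give 6-ethyl-4-hydroxy-5-methylpyran-2-one F2. A three-component reductive alkylation of F2 with 3 and Hantzsch ester (diethyl 2,6-dimethyl-1,4-dihydropyridine-3,5-dicarboxylate, L-proline cat., CH2Cl2, rt) should then deliver 13 by Knoevenagel condensation at C3 and transfer hydrogenation of the arylidene intermediate.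

**Step 4.** Acylation may occur at carbon instead of oxygen, or through a non-chelated enolate, which would give the (E) enol ester that cannot cyclise. Chelation favours the required geometry but also favours attack through carbon, so the two demands pull against each other. The fallback separates them; it sets out from 9 and 7 and returns at 11. Silylation of the sodium enolate of 9 (NaH, Et2O, then Me3SiCl) can only occur at oxygen and should give methyl (Z)-2-methyl-3-(trimethylsilyloxy)pent-2-enoate F3, which can be purified by distillation. Acid 7 would be converted with cyanuric fluoride and pyridine in CH2Cl2 into 3-[2,4,6-tris(benzyloxy)phenyl]propanoyl fluoride F4. A fluoride-catalysed silyl-to-acyl exchange between F3 and F4 (Bu4NF cat., THF, −78 °C) should then give 11, with acylation of the enolate ion pair at oxygen expected to be faster than its rotation.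

**Step 8.** Alkylation may occur at a phenol or ring A oxygen, or a second alkylation may occur at an already substituted ring B carbon with loss of aromaticity. The methylene bridge may also fragment by a retro-Michael pathway in the polyanion. The fallback changes the mechanism from anion alkylation to electrophilic aromatic substitution; it sets out from 16 and returns at 18. Treatment of 16 with 2-methylbut-3-en-2-ol and BF3·OEt2 in dioxane at room temperature generates the prenyl cation, for which the only available π-nucleophilic carbon is C3'. The ring A hydroxyl is not nucleophilic under acid, and short reaction times limit cyclisation to a chroman. This fallback makes no new compound (F0).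

**Step 7.** A second acylation at the remaining ring position may compete. Ipso-protonation at C1' under the Lewis acid may cleave the bridge, and O-acetates may persist. The fallback moves the acylation ahead of the deprotection; it sets out from 13 and returns at 16. The tribenzyl ether 13 would be acetylated with the mixed anhydride from acetic acid and (CF3CO)2O in CH2Cl2, a Lewis-acid-free acylation suited to 1,3,5-trialkoxybenzenes. This should give 3-{[3-acetyl-2,4,6-tris(benzyloxy)phenyl]methyl}-6-ethyl-4-hydroxy-5-methylpyran-2-one F5, and hydrogenolysis (H2, 10% Pd/C, EtOAc) should then give 16 directly.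

## Further compounds

F1 | step 5 | methyl 4-methyl-3,5-dioxoheptanoate | CCC(=O)C(C)C(=O)CC(=O)OC
F2 | step 5 | 6-ethyl-4-hydroxy-5-methylpyran-2-one | CCc1oc(=O)cc(O)c1C
F3 | step 4 | methyl (Z)-2-methyl-3-(trimethylsilyloxy)pent-2-enoate | CC/C(O[Si](C)(C)C)=C(\C)C(=O)OC
F4 | step 4 | 3-[2,4,6-tris(benzyloxy)phenyl]propanoyl fluoride | FC(=O)CCc1c(OCc2ccccc2)cc(OCc2ccccc2)cc1OCc1ccccc1
F0 | step 8 | none | none
F5 | step 7 | 3-{[3-acetyl-2,4,6-tris(benzyloxy)phenyl]methyl}-6-ethyl-4-hydroxy-5-methylpyran-2-one | CCc1oc(=O)c(Cc2c(OCc3ccccc3)cc(OCc3ccccc3)c(C(C)=O)c2OCc2ccccc2)c(O)c1C
A1 | alternative 1 | 2,4-dimethoxy-3-[(6-ethyl-4-methoxy-5-methyl-2-oxopyran-3-yl)methyl]-6-(trimethylsilyl)phenyl trifluoromethanesulfonate | CCc1oc(=O)c(Cc2c(OC)cc([Si](C)(C)C)c(OS(=O)(=O)C(F)(F)F)c2OC)c(OC)c1C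
A2 | alternative 1 | acetic acid | CC(=O)O
A3 | alternative 1 | 3-[(3-acetyl-4-hydroxy-2,6-dimethoxyphenyl)methyl]-6-ethyl-4-methoxy-5-methylpyran-2-one | CCc1oc(=O)c(Cc2c(OC)cc(O)c(C(C)=O)c2OC)c(OC)c1C
A4 | alternative 2 | 2-{[6-ethyl-5-methyl-2-oxo-4-(2-trimethylsilylethoxy)pyran-3-yl]methyl}-3-(triisopropylsilyloxy)cyclobut-2-en-1-one | CCc1oc(=O)c(CC2=C(O[Si](C(C)C)(C(C)C)C(C)C)CC2=O)c(OCC[Si](C)(C)C)c1C
A5 | alternative 2 | triisopropyl[(5-methylhex-4-en-1-yn-1-yl)oxy]silane | CC(C)=CCC#CO[Si](C(C)C)(C(C)C)C(C)C
A6 | alternative 2 | 6-ethyl-3-{[4-hydroxy-3-(3-methylbut-2-enyl)-2,6-bis(triisopropylsilyloxy)phenyl]methyl}-5-methyl-4-(2-trimethylsilylethoxy)pyran-2-one | Oc1cc(O[Si](C(C)C)(C(C)C)C(C)C)c(Cc2c(OCC[Si](C)(C)C)c(C)c(CC)oc2=O)c(O[Si](C(C)C)(C(C)C)C(C)C)c1CC=C(C)C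
A7 | alternative 3 | methyl 2-[(6-ethyl-4-hydroxy-5-methyl-2-oxopyran-3-yl)methyl]-3,5,7-trioxooctanoate (racemic) | CCc1oc(=O)c(CC(C(=O)OC)C(=O)CC(=O)CC(C)=O)c(O)c1C
A8 | alternative 3 | 3-[(3-acetyl-2,4,6-trihydroxyphenyl)methyl]-6-ethyl-4-hydroxy-5-methylpyran-2-one | CCc1oc(=O)c(Cc2c(O)cc(O)c(C(C)=O)c2O)c(O)c1C
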